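The numbers in the tables are calculated on assumed constants, and the scatter is random.

Set this flask beside the autumn run, which has the same charges of starting material and second substrate but 14 µM of enzyme against 28 µM here.

in all of them: second substrate 0.147 M
- winter: starting material 0.20 M; enzyme 28 µM; run made earlier
- summer: starting material 0.31 M; enzyme 28 µM; run made earlier
- autumn: starting material 0.14 M; enzyme 14 µM; run made earlier
- flask: starting material 0.14 M; enzyme 28 µM; time 4.0 d

- winter (time / d: starting material / %, product / %): 0.167: 15.6, 43.3; 0.500: 2.6, 50.8; 0.833: 0.2, 53.1; 1.25: 0, 52.6; 1.67: 0, 52.5; 2.50: 0, 52.4
- summer (time / d: starting material / %, product / %): 0.208: 11.0, 33.3; 0.333: 3.7, 36.2; 0.500: 1.7, 36.7; 0.833: 1.4, 37.6; 1.67: 0.5, 37.7; 2.50: 0.1, 39.0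
- autumn (time / d: starting material / %, product / %): 0.500: 6.2, 45.5; 1.04: 1.3, 49.4; 1.25: 0.7, 50.6; 2.08: 0, 50.4; 2.50: 1.1, 51.3

(scatter of a reading: 1 percentage point)

- in percentages every species weighs as the starting material in it: one homo dimer counts as two
- steps thought possible: starting material + enzyme <-> starting complex; second substrate + starting complex <-> ternary complex; ternary complex -> enzyme + product; enzyme <-> dormant form; 2 starting material -> homo dimer
- the reaction counts as stopped when no species that holds the starting material changes by six tenths of a point or more over the second half of the time

- at 4.0 d, what has stopped the reaction, if anything has (all of the starting material has reacted / the second substrate has run out first / forward and back rates have come level / no working catalyst is left / it is still moving)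
- how much of the starting material has reacted by 4.0 d
- how much product there is at 4.0 d, in percent of the starting material charged

In the autumn run the starting material reads 0 % at 2.08 d, yet product stops near 51.3 %, so I take the rest to be homo dimer. I assume the enzyme's rate follows the enzyme and barely changes with starting material (zero order), while dimer formation follows the square of starting material. With the second substrate held at 0.147 M, the split should then depend on one concentration, which I call the working charge: the charge of starting material times the square root of the ratio of 28 µM to the enzyme charge. For the autumn run that is 0.198 M, close to the winter run's 0.20 M, and their last products differ by 1.1 percentage points, about the scatter. This flask's working charge is 0.14 M, lower than the autumn run's, so it should end higher.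

Call the charge not in product, over the product, the loss ratio. The winter run reads 0.908 and the summer run 1.56, so the ratio grows as the working charge raised to 1.24, the split exponent. From the autumn ratio 0.949, this flask gets 0.618, which is 61.8 % product.

The forecast says all of the starting material has reacted, 100 % reacted and 65 % product, higher than my figure, on the ground of “an irreversible loss second-order in starting material”.

The flask gives 64.4 % product with 100 % reacted: all of the starting material has reacted. Homo dimer holds 35.6 % at 4.00 d. The forecast stands. From the flask's ratio 0.552, the exponent takes a charge of 0.165 M of starting material to a ratio of 0.679, which is 4.8 points less product; the computed flask at that charge has moved by 5 points, and a run of this recipe reading that far low is what would count against the forecast.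

    starting material + enzyme ⇌ starting complex (K = 3.30 L mol⁻¹, k = 2.20 × 10⁵ L mol⁻¹ h⁻¹)
    second substrate + starting complex ⇌ ternary complex (K = 8.60 L mol⁻¹, k = 1.20 × 10⁵ L mol⁻¹ h⁻¹)
    ternary complex → enzyme + product (k = 9800 h⁻¹)
    enzyme ⇌ dormant form (K = 0.640, k = 0.0420 h⁻¹)
    2 starting material → homo dimer (k = 1.50 L mol⁻¹ h⁻¹)

For the neighbour charged with 0.56 M, the summer ratio and the exponent give 3.26, so 23.5 % product. The computed neighbour gives 24.2 %.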